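**Assumptions (one line each)**
- The Ferrier glycosylation of D‑xylal diacetate is assumed to give mainly the 1,4‑trans (β‑D) glycoside, the minor cis anomer being removed by chromatography. If cis predominated, 3,4‑di‑O‑acetyl‑L‑arabinal would be used instead, because only the acetal centre survives step 3.
- tert‑Butyl buta‑2,3‑dienoate is taken as a catalogue reagent.
- Iridoid numbering is used in the explanations: C1 acetal, O2, C3=C4, C5, C6, C7, C8, C9, with C10 on C8 and C11 on C4. β is the face of H‑5/H‑9.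

**Retrosynthetic overview**
1. Target ⇐ selective C11 O‑isovalerylation of a C4 hydroxymethyl triol ⇐ Stille hydroxymethylation of a C4 enol triflate.
2. 7β‑OAc/8α‑OH/10‑OH ⇐ Ti‑directed acetolysis at C7 of a 7α,8α‑epoxy‑10‑ol ⇐ bromohydrin of the Δ7 allylic alcohol (Br⁺ on the convex β face, water at C8 from the α face).
3. Δ7‑8‑carboxylate/4‑ketone bicycle ⇐ phosphine‑catalysed [3+2] cycloaddition of an allenoate onto (S)‑6‑isopropoxy‑2H‑pyran‑3(6H)‑one; this builds the cyclopentene and sets C5/C9 anti to the C1 alkoxy group.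
4. Pyranone ⇐ Ferrier rearrangement, deacetylation and MnO2 oxidation of 3,4‑di‑O‑acetyl‑D‑xylal; sugar C4 sets the acetal centre and is then oxidised away.
5. Ring order: pyran (from the sugar) first, then cyclopentene by [3+2]; C1, C7 and C8 are set afterwards by substrate control.

**Route**

Step 1
Reactants: 1 (3,4‑di‑O‑acetyl‑D‑xylal), 2 (2‑propanol)
Product: 3, isopropyl 4‑O‑acetyl‑2,3‑dideoxy‑β‑D‑glycero‑pent‑2‑enopyranoside [(3S,6S)‑6‑isopropoxy‑3,6‑dihydro‑2H‑pyran‑3‑yl acetate]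
Conditions: i‑PrOH (2 eq), BF3·OEt2 (0.2 eq), CH2Cl2, −20 → 0 °C
Reagents that add atoms: 2‑propanol, CC(C)O
Why: Ferrier rearrangement; the allylic oxocarbenium formed by loss of 3‑OAc is captured at C1 trans to the C4 acetoxy group, so the sugar C4 centre sets the acetal centre (future C1).

Step 2
Reactants: 3
Product: 4, (3S,6S)‑6‑isopropoxy‑3,6‑dihydro‑2H‑pyran‑3‑ol
Conditions: K2CO3 (0.1 eq), MeOH, 0 °C → rt
Reagents that add atoms: none
Why: Zemplén‑type transesterification removes the acetate; the alkyl acetal and alkene are inert to mild base.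

Step 3
Reactants: 4
Product: 5, (6S)‑6‑isopropoxy‑2H‑pyran‑3(6H)‑one
Conditions: activated MnO2 (15 eq), CH2Cl2, rt
Reagents that add atoms: none
Why: Allylic alcohol oxidation to the enone under neutral conditions; the acetal carbon is now the only stereocentre and is not enolised.

Step 4
Reactants: 5, 6 (tert‑butyl buta‑2,3‑dienoate)
Product: 7, tert‑butyl (1S,4aS,7aS)‑1‑isopropoxy‑4‑oxo‑1,3,4,4a,5,7a‑hexahydrocyclopenta[c]pyran‑7‑carboxylate
Conditions: PPh3 (20 mol %), toluene, 80–110 °C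
Reagents that add atoms: tert‑butyl buta‑2,3‑dienoate, C=C=CC(=O)OC(C)(C)C
Why: Lu phosphine‑catalysed [3+2] cycloaddition; the allenoate α‑carbon bonds to the enone β‑carbon (C9) and the γ‑carbon to C5, and approach anti to the pseudo‑axial 6‑alkoxy group gives the cis‑fused ring with H‑5/H‑9 syn to C1–OR.

Step 5
Reactants: 7, 8 (isovaleric anhydride, used with isovaleric acid)
Product: 9, tert‑butyl (1S,4aS,7aS)‑1‑[(3‑methylbutanoyl)oxy]‑4‑oxo‑1,3,4,4a,5,7a‑hexahydrocyclopenta[c]pyran‑7‑carboxylate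
Conditions: i‑BuCO2H (10 eq), (i‑BuCO)2O (3 eq), CSA (0.2 eq), CH2Cl2, 0 °C → rt
Reagents that add atoms: isovaleric acid, CC(C)CC(=O)O; isovaleric anhydride, CC(C)CC(=O)OC(=O)CC(C)C
Why: Acid‑catalysed acetal‑to‑acyloxy‑acetal exchange through the C1 oxocarbenium (the anhydride scavenges i‑PrOH; catalytic CSA leaves the tert‑butyl ester intact); the carboxylic acid adds trans to the C9–C8 bond, giving the 1β ester, and there is no free OH to compete.

Step 6
Reactants: 9
Product: 10, tert‑butyl (1S,4aS,7aS)‑1‑[(3‑methylbutanoyl)oxy]‑4‑[(trifluoromethanesulfonyl)oxy]‑1,4a,5,7a‑tetrahydrocyclopenta[c]pyran‑7‑carboxylate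
Conditions: KHMDS (1.1 eq), THF, −78 °C; PhNTf2, −78 → −20 °C
Reagents that add atoms: N‑phenyl‑bis(trifluoromethanesulfonimide), O=S(=O)(N(c1ccccc1)S(=O)(=O)C(F)(F)F)C(F)(F)F
Why: Kinetic enolisation of the ketone at the unhindered C3 methylene (not the ring‑fusion C5–H) and O‑triflation give the C3=C4 enol triflate; the ketone is far more acidic than either ester, and cis fusion is retained.

Step 7
Reactants: 10
Product: 11, (1S,4aS,7aS)‑1‑[(3‑methylbutanoyl)oxy]‑4‑[(trifluoromethanesulfonyl)oxy]‑1,4a,5,7a‑tetrahydrocyclopenta[c]pyran‑7‑carboxylic acid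
Conditions: TFA/CH2Cl2 (1:3), 0 °C → rt
Reagents that add atoms: none
Why: Acidolysis of the tert‑butyl ester (loss of isobutene); the C1 acyloxy acetal is hard to ionise because O2 is now an electron‑poor enol‑triflate oxygen, and the vinyl triflate is acid‑stable.

Step 8
Reactants: 11
Product: 12, (1S,4aS,7aS)‑7‑(hydroxymethyl)‑4‑[(trifluoromethanesulfonyl)oxy]‑1,4a,5,7a‑tetrahydrocyclopenta[c]pyran‑1‑yl 3‑methylbutanoate
Conditions: i‑BuOCOCl, NMM, THF, −15 °C; then NaBH4, H2O, 0 °C, 15 min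
Reagents that add atoms: none (hydride only)
Why: Mixed carbonic anhydride activation and borohydride reduction convert only the carboxylic acid into the C10 allylic alcohol; the isovalerate and vinyl triflate are untouched, which is why DIBAL on an ester was avoided.

Step 9
Reactants: 12
Product: 13, (1S,4aS,6S,7R,7aS)‑6‑bromo‑7‑hydroxy‑7‑(hydroxymethyl)‑4‑[(trifluoromethanesulfonyl)oxy]‑1,4a,5,6,7,7a‑hexahydrocyclopenta[c]pyran‑1‑yl 3‑methylbutanoate (7β‑Br, 8α‑OH)
Conditions: NBS (1.1 eq), THF/H2O (4:1), NaHCO3, 0 °C, dark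
Reagents that add atoms: N‑bromosuccinimide, O=C1CCC(=O)N1Br; water, O
Why: Bromohydrin formation; Br⁺ adds to the trisubstituted C7=C8 from the convex β face and water opens the bromonium anti at the tertiary C8, setting 8α‑OH, while the triflate‑substituted C3=C4 is too electron‑poor to compete.

Step 10
Reactants: 13
Product: 14, the 7α,8α‑epoxide (7R,8R in iridoid numbering) of 12, with 8β‑CH2OH free and the 1β‑isovalerate and 4‑triflate retained
Conditions: DBU (1.5 eq), CH2Cl2, 0 °C (can be telescoped from step 9)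
Reagents that add atoms: none
Why: Intramolecular Williamson closure; the 8α‑alkoxide displaces the trans 7β‑bromide with inversion at C7, and the non‑nucleophilic base spares the C1 ester.

Step 11
Reactants: 14
Product: 15, (1S,4aS,6S,7R,7aS)‑6‑acetoxy‑7‑hydroxy‑7‑(hydroxymethyl)‑4‑[(trifluoromethanesulfonyl)oxy]‑1,4a,5,6,7,7a‑hexahydrocyclopenta[c]pyran‑1‑yl 3‑methylbutanoate
Conditions: Ti(OiPr)4 (1.5 eq), AcOH (2 eq), CH2Cl2, 0 °C → rt
Reagents that add atoms: acetic acid, CC(=O)O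
Why: Sharpless‑type Ti‑chelate‑directed opening of a 2,3‑epoxy alcohol at C3 (here C7) by the carboxylic acid; SN2 inversion gives 7β‑OAc and leaves 8α‑OH and 10‑OH free.

Step 12
Reactants: 15, 16 ((tributylstannyl)methanol)
Product: 17, (1S,4aS,6S,7R,7aS)‑6‑acetoxy‑7‑hydroxy‑4,7‑bis(hydroxymethyl)‑1,4a,5,6,7,7a‑hexahydrocyclopenta[c]pyran‑1‑yl 3‑methylbutanoate
Conditions: Bu3SnCH2OH (1.5 eq), Pd(PPh3)4 (10 mol %), LiCl (3 eq), 1,4‑dioxane, 85 °C
Reagents that add atoms: (tributylstannyl)methanol, CCCC[Sn](CCCC)(CCCC)CO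
Why: Stille (Kosugi) hydroxymethylation of the enol triflate installs C11 at the alcohol oxidation level under neutral conditions tolerated by the esters and free diol; no stereocentre is touched.

Step 13
Reactants: 17, 18 (isovaleryl chloride)
Product: 19, (1S,4aS,6S,7R,7aS)‑6‑acetoxy‑7‑hydroxy‑7‑(hydroxymethyl)‑4‑{[(3‑methylbutanoyl)oxy]methyl}‑1,4a,5,6,7,7a‑hexahydrocyclopenta[c]pyran‑1‑yl 3‑methylbutanoate
Conditions: PhB(OH)2 (1.1 eq), 4 Å MS, CH2Cl2, rt; then pyridine, i‑BuCOCl (1.2 eq), −20 → 0 °C; pinacol/aq. NaHCO3 work‑up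
Reagents that add atoms: isovaleryl chloride, CC(C)CC(Cl)=O
Why: A transient cyclic phenylboronate masks the 8‑OH/10‑OH 1,2‑diol so that only the allylic C11–OH is esterified; the boronate is removed by transesterification on neutral work‑up, sparing the enol ether and acyloxy acetal.

**Compound list**
1 | 3,4‑di‑O‑acetyl‑D‑xylal | C1=C[C@@H](OC(C)=O)[C@H](OC(C)=O)CO1 | starting material
2 | 2‑propanol | CC(C)O | starting material
3 | isopropyl 4‑O‑acetyl‑2,3‑dideoxy‑β‑D‑glycero‑pent‑2‑enopyranoside | CC(=O)O[C@@H]1CO[C@@H](OC(C)C)C=C1 | intermediate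
4 | (3S,6S)‑6‑isopropoxy‑3,6‑dihydro‑2H‑pyran‑3‑ol | O[C@@H]1CO[C@@H](OC(C)C)C=C1 | intermediate
5 | (6S)‑6‑isopropoxy‑2H‑pyran‑3(6H)‑one | O=C1CO[C@@H](OC(C)C)C=C1 | intermediate
6 | tert‑butyl buta‑2,3‑dienoate | C=C=CC(=O)OC(C)(C)C | starting material
7 | [3+2] adduct (1‑OiPr, 4‑oxo, 7‑CO2tBu) | CC(C)O[C@@H]1OCC(=O)[C@H]2CC=C(C(=O)OC(C)(C)C)[C@@H]12 | intermediate
8 | isovaleric anhydride | CC(C)CC(=O)OC(=O)CC(C)C | starting material
9 | 1β‑isovalerate ketone | CC(C)CC(=O)O[C@@H]1OCC(=O)[C@H]2CC=C(C(=O)OC(C)(C)C)[C@@H]12 | intermediate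
10 | enol triflate tert‑butyl ester | CC(C)CC(=O)O[C@@H]1OC=C(OS(=O)(=O)C(F)(F)F)[C@H]2CC=C(C(=O)OC(C)(C)C)[C@@H]12 | intermediate
11 | enol triflate carboxylic acid | CC(C)CC(=O)O[C@@H]1OC=C(OS(=O)(=O)C(F)(F)F)[C@H]2CC=C(C(=O)O)[C@@H]12 | intermediate
12 | Δ7 C10 allylic alcohol | CC(C)CC(=O)O[C@@H]1OC=C(OS(=O)(=O)C(F)(F)F)[C@H]2CC=C(CO)[C@@H]12 | intermediate
13 | 7β‑bromo‑8α‑hydroxy bromohydrin | CC(C)CC(=O)O[C@@H]1OC=C(OS(=O)(=O)C(F)(F)F)[C@H]2C[C@H](Br)[C@](O)(CO)[C@@H]12 | intermediate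
14 | 7α,8α‑epoxy‑10‑ol | CC(C)CC(=O)O[C@@H]1OC=C(OS(=O)(=O)C(F)(F)F)[C@H]2C[C@H]3O[C@@]3(CO)[C@@H]12 | intermediate
15 | 7β‑acetoxy‑8α,10‑diol enol triflate | CC(C)CC(=O)O[C@@H]1OC=C(OS(=O)(=O)C(F)(F)F)[C@H]2C[C@H](OC(C)=O)[C@](O)(CO)[C@@H]12 | intermediate
16 | (tributylstannyl)methanol | CCCC[Sn](CCCC)(CCCC)CO | starting material
17 | C11 alcohol (8,10,11‑triol) | CC(C)CC(=O)O[C@@H]1OC=C(CO)[C@H]2C[C@H](OC(C)=O)[C@](O)(CO)[C@@H]12 | intermediate
18 | isovaleryl chloride | CC(C)CC(Cl)=O | starting material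
19 | (1S,4aS,6S,7R,7aS)‑6‑acetoxy‑7‑hydroxy‑7‑(hydroxymethyl)‑4‑{[(3‑methylbutanoyl)oxy]methyl}‑1,4a,5,6,7,7a‑hexahydrocyclopenta[c]pyran‑1‑yl 3‑methylbutanoate | CC(=O)O[C@H]1C[C@@H]2C(COC(=O)CC(C)C)=CO[C@@H](OC(=O)CC(C)C)[C@@H]2[C@@]1(O)CO | target

**Totals**
Total steps: 13. Longest linear sequence: 13 (from compound 1).

**Three steps most likely to fail, with fallbacks**
1. Step 4 ([3+2] on the 6‑alkoxy pyranone): regio‑ or facial selectivity may be lower than with a 6‑acyloxy group, and the γ‑acetal proton could epimerise under phosphine catalysis. Fallback: build both rings in one intramolecular inverse‑demand oxa‑Diels–Alder reaction (domino Knoevenagel/hetero‑Diels–Alder of malondialdehyde with an acyclic 2‑deoxy‑D‑ribose‑derived aldehyde carrying the C7/C8 oxygens and a tethered enol ester), giving the C4‑formyl dihydropyran directly.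
2. Step 11 (Ti‑mediated acetolysis at C7): possible attack at C8, transesterification of the C1 acyloxy acetal, or acetyl migration to C10. Fallback: epoxidise 12 from the β face (VO(acac)2/TBHP), hydrolyse under acid catalysis at tertiary C8 with inversion to the 7β,8α,10‑triol, protect 8,10 as an acetonide, acetylate C7, and remove the acetonide at the end.
3. Step 13 (C11 versus C10 acylation): incomplete boronate masking would give C10 or bis esters. Fallback: protect the 8,10‑diol of 15 as an isolated di‑tert‑butylsilylene before the Stille step, acylate the sole free C11–OH, and remove the silylene with HF·pyridine (two extra steps).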